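The runs were generated by integration on assumed constants; scatter was added.

- Thursday's run, with L at 28 mM, reached 10.6% of X at 4.00 min; Saturday's run, with L at 44 mM, reached 9.6% at 4.00 min.

| flask | L | J | E | remark | time | volume of the second phase over the first |
|---|---|---|---|---|---|---|
| Thursday's | 28 mM | 40 mM | 20 mM | run made earlier |  |  |
| Saturday's | 44 mM | 40 mM | 20 mM | run made earlier |  |  |
| flask | 20 mM | 40.0 mM | 20.0 mM |  | 4.0 min | 0.25 |

| run | time / min | X / % |
|---|---|---|
| Thursday's | 0.667 | 1.0 |
| Thursday's | 1.33 | 3.7 |
| Thursday's | 2.00 | 4.3 |
| Thursday's | 3.00 | 7.7 |
| Thursday's | 4.00 | 10.6 |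
| Thursday's | 5.00 | 15.9 |
| Saturday's | 0.250 | 0.1 |
| Saturday's | 0.667 | 1.3 |
| Saturday's | 1.33 | 3.0 |
| Saturday's | 2.00 | 4.2 |
| Saturday's | 3.00 | 7.4 |
| Saturday's | 4.00 | 9.6 |
| Saturday's | 5.00 | 12.8 |

(standard deviation of a reading: 0.5 percentage points)

- in the second phase: J; everything else is in the first
- charges count per volume of the first phase; a concentration in a rate is the amount of a species over the volume of its own phase; every rate counts per litre of the first phase
- the numbers in the tables scatter by 0.5 percentage points (one standard deviation)
- the earlier runs hold the two phases in the same ratio of volumes as the flask asked about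

- midnight: doubling the amount of J, all else as stated
- winter: doubling the transfer coefficient of J, all else as stated

1. X at 4.0 min, in percent of the L charged
2. the change that raises the amount of X at 4.0 min, in percent of the L charged most ("none" if none brings more than 2 percentage points) (midnight / winter / none)
3. amount of X at 4.0 min, in percent of the L charged, after winter

- Two times carry the estimate: the 4.0 min allowed, and the lifetime of L into X, the time a constant first-order conversion needs to take L down by a factor e.
- Read from the readings at 4.00 min, that lifetime is 35.7 min in Thursday's run and 39.6 min in Saturday's run, each carrying the scatter of 0.5 percentage points.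
- Between these two runs the charge of L rose by a factor of 1.57 and the lifetime read by 1.11, so over these charges L reads as pseudo-first-order, and this reckoning takes no third time for its charge.
- The flask shares J, E and the phase ratio with Thursday's run, its nearest charge, so my reckoning carries that lifetime over: the ratio 0.112 gives 10.6% of X.
- Both runs hold J at 40 mM, so this lifetime gives no reading on midnight, and the runs state no change of the transfer coefficient that would speak to winter.
- The forecast stands higher than this reckoning, at 11.3%; it names midnight and puts winter at 12.7%, holding that “the rate is close to first order in L”.
- The flask gives 12.2%; midnight gains 14 points, and winter gains 8.8 points, reaching 20.9%.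

    G + X → Z (k = 0.520 /M/s)
    G ⇌ J, rate k2*([G] - [J]/K2) per volume of the first phase (partition coefficient = 1.70, kL = 0.00200 /s)
    G + E → Q (k = 6.80 /M/s)
    L + G → X (k = 0.290 /M/s)

- Counted the same way from X, the flask's lifetime is 30.8 min, shorter than the one read from Thursday's run, and winter's is 17.0 min. The neighbouring flask, the same charges read at 1.5 min, is reckoned from Thursday's lifetime at 4.11% and gives 3.33%. Its own lifetime is 44.3 min, longer than the flask's. That neighbour still holds 44% of its E and 1.71 mM of G, while the flask at 4.00 min holds 3.0% of its E and 3.84 mM of G.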